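## Retrosynthetic overview

1. Endgame in two directions at once: the target comes from a twofold chelation-controlled reduction of a bis(α-aryloxy ketone). That ketone is made by twofold SN2 etherification of a symmetric bisphenol core with an (R)-lactate-derived α-tosyloxy ketone (inversion to S, then erythro reduction gives 1R,2S in both arms).
2. The oxolane is not closed as a five-membered ring. A 2,3-diaryloxirane is expanded by two atoms: its C–C bond is cleaved to a carbonyl ylide, which takes up maleic anhydride in a (3+2) cycloaddition and forms C2–C3 and C4–C5 at once. The fused anhydride is a temporary ring that locks C3/C4 cis; it is opened by hydride in the same flask and its two carbons are later reduced to the methyl groups.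
3. Enabling feature: the C2–O1–C5 segment of the oxolane, an ether oxygen between two benzylic CH carbons that each carry a para-oxygenated aryl ring, is a masked diaryl carbonyl ylide. The ring is meso-type (2,3-trans, 3,4-cis, 4,5-trans, two identical arms), so only its relative configuration must be controlled, and C2/C5 can be set by thermodynamic equilibration.
4. The oxirane comes from a symmetric stilbene, made by McMurry coupling of O-benzylvanillin (union of two carbonyl carbons of like polarity).
5. Ring order: oxirane (step 2), then oxolane fused to the anhydride with reductive opening of the anhydride ring (step 3), then deoxygenation to the methyl groups (steps 4 and 5). The four arene rings are bought.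

Key step: step 3

Remark on the chemistry: 3,4-dimethoxyphenylmagnesium bromide is taken as the commercial THF solution; dimethyldioxirane (in acetone) and Zn(BH4)2 (in Et2O) are used as stock solutions prepared beforehand; in step 3 maleic anhydride is used in about 1.5-fold amount relative to the oxirane.

## Route

Step 1
Reactants: 1 4-(benzyloxy)-3-methoxybenzaldehyde (two equivalents)
Product: 2 (E)-1,2-bis[4-(benzyloxy)-3-methoxyphenyl]ethene
Conditions: TiCl4, Zn dust, THF, 0 °C then reflux
Reagents that add atoms: none
Why: McMurry coupling: low-valent titanium formed from TiCl4 and Zn joins the two aldehyde carbons, which are both electrophilic, through a titanium pinacolate and deoxygenates it to the alkene, the E isomer being favoured for diaryl cases; no stereocentre is set and the aryl benzyl ethers are inert.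

Step 2
Reactants: 2 (E)-1,2-bis[4-(benzyloxy)-3-methoxyphenyl]ethene
Product: 3 trans-2,3-bis[4-(benzyloxy)-3-methoxyphenyl]oxirane (racemic)
Conditions: dimethyldioxirane (acetone solution), CH2Cl2/acetone, 0 °C; evaporate and use crude
Reagents that add atoms: dimethyldioxirane, CC1(C)OO1
Why: Epoxidation of the electron-rich alkene by dimethyldioxirane is a concerted, stereospecific oxygen transfer (E-alkene to trans-oxirane) under neutral conditions, which spares the acid-labile bis(p-alkoxyaryl)oxirane from Meinwald rearrangement; its configuration is erased in step 3, so any cis isomer is equally usable.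

Step 3
Reactants: 3 trans-2,3-bis[4-(benzyloxy)-3-methoxyphenyl]oxirane; 4 maleic anhydride
Product: 8 all-cis {2,5-bis[4-(benzyloxy)-3-methoxyphenyl]oxolane-3,4-diyl}dimethanol (meso), via ring-opened radical cation 5 (not isolated), via carbonyl ylide 6 (not isolated), via all-cis fused anhydride 7 (not isolated)
Conditions: (a) 1,4-dicyanonaphthalene (0.2 equiv), hν (350 nm, Pyrex), MeCN, argon, rt; (b) evaporate under vacuum, then LiAlH4, THF, 0 °C to rt; aqueous work-up
Reagents that add atoms: none
Why: The excited sensitizer oxidises the electron-rich oxirane 3 to its radical cation, whose bis-benzylic C–C bond cleaves to the open radical cation 5, and back electron transfer from the sensitizer radical anion gives the W-shaped carbonyl ylide 6, which adds to maleic anhydride 4 as a 1,3-dipole to give the fused anhydride 7. The closest known reaction type is the electron-transfer-sensitised (3+2) cycloaddition of 2,3-diaryloxiranes with electron-poor alkenes. The oxolane ring is closed by an intermolecular suprafacial (3+2) cycloaddition that inserts C3 and C4 into the former oxirane C–C bond and forms C2–C3 and C4–C5 together, a two-atom ring expansion from three to five members. C3 and C4 are forced cis by the five-membered anhydride ring of the dipolarophile, which cannot isomerise; C2 and C5 come out cis to each other from the W geometry of the ylide, into which cis- and trans-oxirane both relax, and cis to the anhydride from endo approach. The only selectivity the route needs from this step is the cis relation of C3 and C4, which the cyclic dipolarophile secures (the C2/C5 configuration is provisional and is reset in step 6, so an exo adduct or a 2,5-trans isomer formed alongside need not be separated), while chemoselectivity for C–C over C–O cleavage rests on the two p-alkoxyaryl groups, which stabilise both termini of the ylide, and on acid-free, oxygen-free conditions. Because 7 is moisture-sensitive it is not purified: after removal of MeCN and excess 4 under vacuum, LiAlH4 reduces both anhydride carbonyls to CH2OH (the ring oxygen of the anhydride leaves with the aluminium salts) without touching C3, C4, the benzylic ring C–O bonds or the aryl ethers, and the stable diol 8 is isolated.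

Step 4
Reactants: 8 all-cis diol
Product: 9 all-cis {2,5-bis[4-(benzyloxy)-3-methoxyphenyl]oxolane-3,4-diyl}bis(methylene) dimethanesulfonate (meso)
Conditions: MsCl (3 equiv), Et3N, CH2Cl2, −20 °C
Reagents that add atoms: methanesulfonyl chloride, CS(=O)(=O)Cl
Why: Twofold O-sulfonylation of the primary alcohols (sulfene pathway with Et3N) at low temperature is faster than displacement of a mesylate by the neighbouring hydroxyl, so the bis-mesylate should form without closing a second oxolane.

Step 5
Reactants: 9 all-cis bis-mesylate
Product: 10 all-cis meso-(2S,3R,4S,5R)-2,5-bis[4-(benzyloxy)-3-methoxyphenyl]-3,4-dimethyloxolane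
Conditions: LiEt3BH, THF, 0 °C to rt
Reagents that add atoms: none
Why: SN2 displacement of both primary methanesulfonates by hydride from LiEt3BH turns each CH2OMs into CH3 without involving any stereocentre, so the all-cis configuration is carried over unchanged.

Step 6
Reactants: 10 all-cis 3,4-dimethyloxolane
Product: 11 meso-(2S,3S,4R,5R)-2,5-bis[4-(benzyloxy)-3-methoxyphenyl]-3,4-dimethyloxolane (2,3-trans, 3,4-cis, 4,5-trans)
Conditions: BF3·OEt2 (0.3 equiv), CH2Cl2, −20 to 0 °C; Et3N quench
Reagents that add atoms: none
Why: Lewis-acid-mediated epimerisation under thermodynamic control: BF3 reversibly ionises the benzylic C2–O and C5–O bonds to p-alkoxybenzyl cations that re-close from either face, so both aryl groups move trans to their neighbouring methyl groups (least eclipsing strain) while C3 and C4, which lie off the ionisation path, keep their cis relation; this funnels every C2/C5 isomer from step 3 into one meso compound.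

Step 7
Reactants: 11 meso-(2S,3S,4R,5R) dibenzyl ether
Product: 12 meso-4,4'-[(2S,3S,4R,5R)-3,4-dimethyloxolane-2,5-diyl]bis(2-methoxyphenol)
Conditions: H2 (1 atm), 10% Pd/C, EtOAc, rt
Reagents that add atoms: none
Why: Catalytic hydrogenolysis cleaves the two O-benzyl ethers much faster than the hindered secondary benzylic C–O bonds of the oxolane in a non-acidic solvent at 1 atm, so the ring and its four stereocentres should survive when the reaction is stopped at full debenzylation.

Step 8
Reactants: 13 methyl (R)-lactate
Product: 14 (2R)-2-hydroxy-1-(morpholin-4-yl)propan-1-one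
Conditions: morpholine (neat), 85 °C
Reagents that add atoms: morpholine, C1COCCN1
Why: Aminolysis of the ester by neat morpholine gives the amide without a base able to enolise it, so the (R) centre is retained.

Step 9
Reactants: 14 (2R)-2-hydroxy-1-(morpholin-4-yl)propan-1-one; 15 3,4-dimethoxyphenylmagnesium bromide (2.5 equiv)
Product: 16 (2R)-1-(3,4-dimethoxyphenyl)-2-hydroxypropan-1-one
Conditions: THF, −10 °C to rt; aq. NH4Cl
Reagents that add atoms: none
Why: Nucleophilic acyl substitution on a morpholine amide by an aryl Grignard reagent stops at the ketone because the magnesium-chelated tetrahedral intermediate (Weinreb-type behaviour) collapses only on work-up; the first equivalent deprotonates the hydroxyl and the (R) centre is not touched.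

Step 10
Reactants: 16 (2R)-1-(3,4-dimethoxyphenyl)-2-hydroxypropan-1-one
Product: 17 (2R)-1-(3,4-dimethoxyphenyl)-1-oxopropan-2-yl 4-methylbenzenesulfonate
Conditions: TsCl, Et3N, DMAP (cat.), CH2Cl2, 0 °C
Reagents that add atoms: 4-methylbenzenesulfonyl chloride, Cc1ccc(cc1)S(=O)(=O)Cl
Why: Sulfonylation of the secondary alcohol with TsCl and DMAP catalysis occurs at oxygen, so the C–O bond and the (R) configuration are retained.

Step 11
Reactants: 12 meso bisphenol; 17 (2R)-tosylate (2.4 equiv)
Product: 18 (2S,2'S)-2,2'-{[(2S,3S,4R,5R)-3,4-dimethyloxolane-2,5-diyl]bis[(2-methoxy-4,1-phenylene)oxy]}bis[1-(3,4-dimethoxyphenyl)propan-1-one]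
Conditions: K2CO3, 18-crown-6 (cat.), MeCN, 0 °C to rt
Reagents that add atoms: none
Why: Twofold Williamson ether synthesis: each phenoxide displaces the α-keto tosylate by SN2 (accelerated by the adjacent carbonyl) with inversion, setting (S) at both new C–O stereocentres, and a weak, sparingly soluble carbonate base keeps enolisation of electrophile and product slow; both ends react alike, so one operation serves the two arms.

Step 12
Reactants: 18 bis(α-aryloxy ketone)
Product: 19 (1R,1'R,2S,2'S)-2,2'-{[(2S,3S,4R,5R)-3,4-dimethyloxolane-2,5-diyl]bis[(2-methoxy-4,1-phenylene)oxy]}bis[1-(3,4-dimethoxyphenyl)propan-1-ol] (target)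
Conditions: Zn(BH4)2, Et2O/THF, −30 to 0 °C; aq. NH4Cl
Reagents that add atoms: none
Why: Twofold chelation-controlled ketone reduction: Zn bridges the carbonyl oxygen and the α-aryloxy oxygen in a five-membered chelate and hydride enters from the face of the α-hydrogen, which gives the erythro (1R,2S) alcohol at each end independently of the remote core.

## Compound list

1 | 4-(benzyloxy)-3-methoxybenzaldehyde | COc1cc(C=O)ccc1OCc1ccccc1 | starting material
2 | (E)-1,2-bis[4-(benzyloxy)-3-methoxyphenyl]ethene | COc1cc(/C=C/c2ccc(OCc3ccccc3)c(OC)c2)ccc1OCc1ccccc1 | intermediate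
3 | trans-2,3-bis[4-(benzyloxy)-3-methoxyphenyl]oxirane (racemic, one enantiomer drawn) | COc1cc(ccc1OCc1ccccc1)[C@@H]1O[C@H]1c1ccc(OCc2ccccc2)c(OC)c1 | intermediate
4 | maleic anhydride | O=C1OC(=O)C=C1 | starting material
5 | ring-opened radical cation of 3 (oxocarbenium/benzyl radical) | COc1cc(ccc1OCc1ccccc1)C=[O+][CH]c1ccc(OCc2ccccc2)c(OC)c1 | intermediate
6 | bis[4-(benzyloxy)-3-methoxyphenyl] carbonyl ylide (W-shaped, both aryl groups exo) | COc1cc(ccc1OCc1ccccc1)C=[O+][CH-]c1ccc(OCc2ccccc2)c(OC)c1 | intermediate
7 | all-cis 4,6-bis[4-(benzyloxy)-3-methoxyphenyl]-3a,4,6,6a-tetrahydro-1H,3H-furo[3,4-c]furan-1,3-dione (meso) | COc1cc(ccc1OCc1ccccc1)[C@H]1O[C@@H](c2ccc(OCc3ccccc3)c(OC)c2)[C@H]2C(=O)OC(=O)[C@@H]12 | intermediate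
8 | all-cis {2,5-bis[4-(benzyloxy)-3-methoxyphenyl]oxolane-3,4-diyl}dimethanol (meso) | COc1cc(ccc1OCc1ccccc1)[C@H]1O[C@@H](c2ccc(OCc3ccccc3)c(OC)c2)[C@@H](CO)[C@H]1CO | intermediate
9 | all-cis {2,5-bis[4-(benzyloxy)-3-methoxyphenyl]oxolane-3,4-diyl}bis(methylene) dimethanesulfonate (meso) | COc1cc(ccc1OCc1ccccc1)[C@H]1O[C@@H](c2ccc(OCc3ccccc3)c(OC)c2)[C@@H](COS(C)(=O)=O)[C@H]1COS(C)(=O)=O | intermediate
10 | all-cis meso-(2S,3R,4S,5R)-2,5-bis[4-(benzyloxy)-3-methoxyphenyl]-3,4-dimethyloxolane | COc1cc(ccc1OCc1ccccc1)[C@H]1O[C@@H](c2ccc(OCc3ccccc3)c(OC)c2)[C@@H](C)[C@H]1C | intermediate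
11 | meso-(2S,3S,4R,5R)-2,5-bis[4-(benzyloxy)-3-methoxyphenyl]-3,4-dimethyloxolane (2,3-trans, 3,4-cis, 4,5-trans) | COc1cc(ccc1OCc1ccccc1)[C@H]1O[C@@H](c2ccc(OCc3ccccc3)c(OC)c2)[C@H](C)[C@@H]1C | intermediate
12 | meso-4,4'-[(2S,3S,4R,5R)-3,4-dimethyloxolane-2,5-diyl]bis(2-methoxyphenol) | COc1cc(ccc1O)[C@H]1O[C@@H](c2ccc(O)c(OC)c2)[C@H](C)[C@@H]1C | intermediate
13 | methyl (R)-lactate | C[C@@H](O)C(=O)OC | starting material
14 | (2R)-2-hydroxy-1-(morpholin-4-yl)propan-1-one | C[C@@H](O)C(=O)N1CCOCC1 | intermediate
15 | 3,4-dimethoxyphenylmagnesium bromide | COc1ccc([Mg]Br)cc1OC | starting material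
16 | (2R)-1-(3,4-dimethoxyphenyl)-2-hydroxypropan-1-one | C[C@@H](O)C(=O)c1ccc(OC)c(OC)c1 | intermediate
17 | (2R)-1-(3,4-dimethoxyphenyl)-1-oxopropan-2-yl 4-methylbenzenesulfonate | C[C@@H](OS(=O)(=O)c1ccc(C)cc1)C(=O)c1ccc(OC)c(OC)c1 | intermediate
18 | (2S,2'S)-2,2'-{[(2S,3S,4R,5R)-3,4-dimethyloxolane-2,5-diyl]bis[(2-methoxy-4,1-phenylene)oxy]}bis[1-(3,4-dimethoxyphenyl)propan-1-one] | COc1ccc(C(=O)[C@H](C)Oc2ccc([C@H]3O[C@@H](c4ccc(O[C@@H](C)C(=O)c5ccc(OC)c(OC)c5)c(OC)c4)[C@H](C)[C@@H]3C)cc2OC)cc1OC | intermediate
19 | (1R,1'R,2S,2'S)-2,2'-{[(2S,3S,4R,5R)-3,4-dimethyloxolane-2,5-diyl]bis[(2-methoxy-4,1-phenylene)oxy]}bis[1-(3,4-dimethoxyphenyl)propan-1-ol] | COc1ccc([C@@H](O)[C@H](C)Oc2ccc([C@H]3O[C@@H](c4ccc(O[C@@H](C)[C@H](O)c5ccc(OC)c(OC)c5)c(OC)c4)[C@H](C)[C@@H]3C)cc2OC)cc1OC | target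

## Step count and risks

Total step count: 12. Longest linear sequence: 9 steps (steps 1 to 7, then 11 and 12); steps 8 to 10 form the side-chain branch.

Steps most likely to fail:

Step 3. The oxirane radical cation may be diverted into C–O heterolysis and rearrangement, back electron transfer may outrun trapping of the ylide, the electron-rich adduct may be photo-oxidised further, or the crude photolysate may consume hydride unproductively in the reduction stage, so that little diol accumulates. The fallback sets out from 1 and comes back at 11, building the ring from an open chain with known chemistry. Addition of EtMgBr to 1 (THF, 0 °C) should give 1-[4-(benzyloxy)-3-methoxyphenyl]propan-1-ol F1, and MnO2 (CH2Cl2) should oxidise it to 1-[4-(benzyloxy)-3-methoxyphenyl]propan-1-one F2. Oxidative homocoupling of its lithium enolate (LDA, THF, −78 °C; then CuCl2, DMF) joins the two α-carbons; the meso isomer, meso-1,4-bis[4-(benzyloxy)-3-methoxyphenyl]-2,3-dimethylbutane-1,4-dione F3, is collected by crystallisation while the racemic isomer is re-equilibrated with NaOMe in MeOH. LiAlH4 should then give meso-1,4-bis[4-(benzyloxy)-3-methoxyphenyl]-2,3-dimethylbutane-1,4-diol F4 (carbinol centres unassigned). Acid-mediated cyclodehydration (TsOH cat., CH2Cl2) closes the oxolane through the same benzylic cations as in step 6 and should end at 11.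

Step 6. Epimerisation may stay incomplete, or the ring-opened benzylic cation may lose a proton (eroding the C3/C4 cis relation on re-addition) or alkylate another arene. The fallback sets out from 10 and comes back at 12, moving the equilibration to the free phenol. Hydrogenolysis of 10 (H2, 10% Pd/C, EtOAc) should give all-cis 4,4'-(3,4-dimethyloxolane-2,5-diyl)bis(2-methoxyphenol) F5. Its para-hydroxy groups assist ionisation of the benzylic C–O bonds (quinone-methide-type cation), so a weak Brønsted acid (pyridinium p-toluenesulfonate or a trace of CF3CO2H, CH2Cl2, rt) should suffice to epimerise C2 and C5 to 12, at an acidity too low for the elimination pathway.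

Step 11. Base-induced enolisation may epimerise the α-carbon of the tosylate or of the product, and the second alkylation may lag behind the first. The fallback sets out from 12 and 13 and comes back at 18, forming the aryl ether before the ketone exists. Mitsunobu etherification of both phenols of 12 with methyl (R)-lactate 13 (PPh3, DIAD, THF, 0 °C to rt) proceeds with inversion under non-basic conditions and should give dimethyl (2S,2'S)-2,2'-{[(2S,3S,4R,5R)-3,4-dimethyloxolane-2,5-diyl]bis[(2-methoxy-4,1-phenylene)oxy]}dipropanoate F6. Conversion to the corresponding bis(N-methoxy-N-methylpropanamide) F7 (MeNHOMe·HCl, i-PrMgCl, THF, −20 °C) and twofold addition of 15 (THF, 0 °C) should give 18.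

Further compounds
F1 | step 3 | 1-[4-(benzyloxy)-3-methoxyphenyl]propan-1-ol (racemic) | CCC(O)c1ccc(OCc2ccccc2)c(OC)c1
F2 | step 3 | 1-[4-(benzyloxy)-3-methoxyphenyl]propan-1-one | CCC(=O)c1ccc(OCc2ccccc2)c(OC)c1
F3 | step 3 | meso-1,4-bis[4-(benzyloxy)-3-methoxyphenyl]-2,3-dimethylbutane-1,4-dione | COc1cc(ccc1OCc1ccccc1)C(=O)[C@@H](C)[C@@H](C)C(=O)c1ccc(OCc2ccccc2)c(OC)c1
F4 | step 3 | meso-1,4-bis[4-(benzyloxy)-3-methoxyphenyl]-2,3-dimethylbutane-1,4-diol (carbinol centres unassigned) | COc1cc(ccc1OCc1ccccc1)C(O)[C@@H](C)[C@@H](C)C(O)c1ccc(OCc2ccccc2)c(OC)c1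
F5 | step 6 | all-cis meso-4,4'-[(2S,3R,4S,5R)-3,4-dimethyloxolane-2,5-diyl]bis(2-methoxyphenol) | COc1cc(ccc1O)[C@H]1O[C@@H](c2ccc(O)c(OC)c2)[C@@H](C)[C@H]1C
F6 | step 11 | dimethyl (2S,2'S)-2,2'-{[(2S,3S,4R,5R)-3,4-dimethyloxolane-2,5-diyl]bis[(2-methoxy-4,1-phenylene)oxy]}dipropanoate | COC(=O)[C@H](C)Oc1ccc(cc1OC)[C@H]1O[C@@H](c2ccc(O[C@@H](C)C(=O)OC)c(OC)c2)[C@H](C)[C@@H]1C
F7 | step 11 | (2S,2'S)-2,2'-{[(2S,3S,4R,5R)-3,4-dimethyloxolane-2,5-diyl]bis[(2-methoxy-4,1-phenylene)oxy]}bis(N-methoxy-N-methylpropanamide) | CON(C)C(=O)[C@H](C)Oc1ccc(cc1OC)[C@H]1O[C@@H](c2ccc(O[C@@H](C)C(=O)N(C)OC)c(OC)c2)[C@H](C)[C@@H]1C
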